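**The question.** How far does the electrophile get in 12 h once the free base is cut from 2.1 M to 1.50 M, and how much of the unused nucleophile is then free?

the same everywhere: electrophile 0.50 M; nucleophile 0.525 M

|  | free base | protic impurity | remark | time |
|---|---|---|---|---|
| spring | 2.1 M | 10 mM | run made earlier |  |
| flask | 1.50 M | 10.0 mM |  | 12 h |

spring run (percent of the electrophile charged)

| time / h | electrophile / % | target / % |
|---|---|---|
| 0.667 | 69.9 | 30.0 |
| 2.00 | 52.7 | 48.9 |
| 3.00 | 44.5 | 53.6 |
| 5.00 | 41.9 | 58.6 |
| 8.00 | 39.5 | 60.2 |
| 10.0 | 38.1 | 61.1 |
| 12.0 | 37.7 | 60.7 |

(each reading ± 0.5 percentage points)

- the earlier runs do not show how much of nucleophile is bound; that part of a forecast is a guess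
- no earlier run changes the charge of free base; that part of a forecast is a guess

1. part of the electrophile that has reacted at 12 h
2. share of the unused nucleophile that is free and not bound as protonated nucleophile, at 12 h

**Early slope.** In the spring run the electrophile lost reappears as target, so I read the target curve as conversion. Over the first 0.667 h it climbs at 0.450 h⁻¹, as a fraction of the charge.

**The knee.** I suppose each turn spends one nucleophile in the bond and a second to hold the acid set free, and the protic impurity spends its own amount. The nucleophile charge less the impurity, divided by two electrophile charges, is then 51.5%, the knee fraction, where on this count the nucleophile is used up. On the same count it serves fewer turns than there is electrophile, so it is the limiting reagent from the start. The spring target passes it between 2.00 h and 3.00 h, and in that same interval it overtakes the electrophile.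

**The level.** From 3.00 h the slope is 0.00789 h⁻¹, less than the early one. The reading reaches 60.7% at 12.0 h, which is 9.2 percentage points past the knee. I take that excess as acid held by free base instead of nucleophile.

**My reckoning.** This flask has the same knee fraction, 51.5%. If the excess scales with the base charge, the level is 58.1%; if it ignores the base, it stays near 60.7%. I commit to that bracket.

**The forecast.** It gives 60.5% (57% to 62.5%) reacted and 3.5% (1.5% to 7%) free, on the ground that “the nucleophile is being titrated”. Its conversion stands in the upper part of my bracket.

**The result.** This flask gives 61.4% reacted, with 1.44% of the unused nucleophile free.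

    acid set free + free base ⇌ salt of the base, settled at all times (K = 8300 M⁻¹)
    nucleophile + acid set free ⇌ protonated nucleophile, settled at all times (K = 8000 M⁻¹)
    nucleophile + protic impurity → quenched reagent (k = 0.475 M⁻¹ min⁻¹)
    electrophile + nucleophile → acid set free + target (k = 0.0241 M⁻¹ min⁻¹)
    2 free base → self-condensation product (k = 0.0836 M⁻¹ min⁻¹)

This flask stands 9.9 points past the knee fraction, which counted on two electrophile charges is 0.0988 M, and its salt of the base holds 0.0933 M at 12 h. The neighbour flask with 0.13 M of nucleophile has a knee fraction of 12.0%; it reaches 19.5% at 12 h, with 0.0708 M in its salt of the base.

(The data were computed for an exercise; noise was put on by code.)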